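A small charge of substrate, 0.40 M with 15 mM of free catalyst, reads 97.5% of the charge as target after 15.0 min in the larch run, while the alder run, with 5 mM of free catalyst, reads 48.0% at that time. The new flasks carry 10 mM of free catalyst, between those two, and charges of substrate from 0.40 M up to 1.5 M.

| setting | larch | alder | Saturday's | Friday's | Tuesday's | Sunday's |
|---|---|---|---|---|---|---|
| substrate | 0.40 M | 0.40 M | 0.40 M | 0.60 M | 1.0 M | 1.5 M |
| free catalyst | 15 mM | 5 mM | 10 mM | 10 mM | 10 mM | 10 mM |
| remark | run made earlier | run made earlier |  |  |  |  |
| time |  |  | 1.0 h | 1.0 h | 1.0 h | 1.0 h |

| larch: time / min | larch: target / % | alder: time / min | alder: target / % |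
|---|---|---|---|
| 8.00 | 73.3 | 3.00 | 9.7 |
| 15.0 | 97.5 | 10.0 | 33.8 |
| 20.0 | 97.6 | 15.0 | 48.0 |
| 30.0 | 98.0 | 25.0 | 74.6 |
| 40.0 | 98.0 | 40.0 | 94.8 |

(scatter of a reading: 0.5 percentage points)

- in percentages every species weighs as the substrate in it: one side product counts as two
- for target the crystals are counted in
- as a solid, counted per litre of solution: crystals
- what was read earlier has a scatter of 0.5 percentage points, one standard deviation
- candidate steps: substrate + free catalyst -> catalyst intermediate; catalyst intermediate <-> free catalyst + target; substrate + target -> side product; crystals <-> target
- the concentration of target that is asked is that of its free form alone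
- "hardly changes" means that all values lie within two and a half points (for a concentration: within two and a half percent of the largest)

- [target] (only what is free in solution) at the end for Saturday's, Friday's, Tuesday's, Sunday's, in this order
- the course of these numbers from the first flask to the last (falls, then rises / hardly changes / rises all the way / rises, then falls / falls all the way)

The alder reading gives a turnover number, target made per catalyst per minute, of 2.56 /min, and the first larch reading gives 2.44 /min, so the rate follows the catalyst. By my own reckoning, that turnover number gives Saturday's flask 15.6 min and Sunday's flask, with the largest charge, 58.6 min. This is the clearing time, the charge divided by catalyst times turnover number. Sunday's value is still under 1.0 h, so the smaller charges should clear with time to spare.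

Two chemists accept this and still disagree. The question is about free target. One, who made the forecast, holds that free target follows the charge: 0.387 M, 0.56 M, 0.85 M, 1.05 M, so the row rises all the way. Of crystals this chemist says “I assume no cap”.

The other holds that crystals are among the candidate steps and that the readings count them as target, so those readings cannot speak against a ceiling. Once a flask has cleared, she expects free target to stand at that ceiling whatever the charge was, which makes the row flat. No reading carries a level, so she names none: her claim is a shape and the forecast's is a set of numbers.

The simulation gives 0.320 M, 0.320 M, 0.320 M, 0.320 M, so the row hardly changes, as the second chemist expected.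

    substrate + free catalyst → catalyst intermediate (k = 1.39 /M/s)
    catalyst intermediate ⇌ free catalyst + target (K = 0.870 M, k = 0.0496 /s)
    substrate + target → side product (k = 1.33 × 10⁻⁴ /M/s)
    crystals ⇌ target, rate k4*(cs4 - [target]) while solid is left; crystals form when [target] > cs4 (solubility = 0.320 M, k = 0.0528 /s)

Free target is 80.0% of Saturday's charge, and the forecast's rising row belongs below 0.32 M, the level under which crystals do not form. Half of Saturday's clearing time is 7.80 min, and that flask's release of target from the catalyst intermediate had half its turnover done by 7.59 min. An excess of free target over the ceiling has a half-life of 13.1 s, far shorter than Sunday's clearing time of 58.6 min. At 1.00 h Sunday's flask holds 0.048% of its substrate, and its free target is 21.3% of the charge.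

(All runs stem from a simulated flask for an exercise; scatter was added.)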